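**Assumption:** labdane/drimane numbering (C1–C17) is used for the terpenoid half, quinone 34 is numbered as in its name, and compounds 2, 5 and 13 are bought as such.

## Retrosynthetic overview

1. Ring C is closed last by an endo [4+2] between the (12Z)-labdatrienone 22 (diene C12–C15) and flavone-quinone 34 (C2=C3), forming C12–C2 and C15–C3.
2. 22 comes from the 8-keto-9-ol 18 by C8 methylenation, C7 allylic oxidation and alkyne semireduction.
3. Key step: the C9–O bond of 18 is made by radical decarboxylative hydroxylation of a β-keto carboxylate (C9–C11 first by enolate alkylation, oxygen last, from the α-face).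
4. Rings A and B are formed together by cation–olefin bicyclisation of the acyclic β-keto ester 11; its only stereocentre (C2, from (S)-epichlorohydrin) controls C5 and C10.
5. 34 comes from CAN oxidation of flavone 33; the pyranone ring is made by Mentzer condensation. Ring order: A+B (step 6), pyranone (step 18), quinone ring unmasked (step 20), ring C (step 21).

## Route

Step 1
Reactants: 1 (S)-epichlorohydrin; 2 isopropenylmagnesium bromide
Product: 4 (S)-2-(2-methylprop-2-en-1-yl)oxirane, via chlorohydrin 3 (not isolated)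
Conditions: CuI (10 mol%), THF, −40 → 0 °C; then aq NaOH, 25 °C
Reagents that add atoms: none
Why: Cu-catalysed Grignard opening of the epoxide at its CH2 terminus, then Williamson ring closure; the C–O bond at the stereocentre is never broken, so it becomes C2 of the target unchanged.

Step 2
Reactants: 4 (S)-2-(2-methylprop-2-en-1-yl)oxirane; 5 lithium acetylide–ethylenediamine complex
Product: 6 (S)-6-methylhept-6-en-1-yn-4-ol
Conditions: DMSO, 0 → 25 °C; H2O
Reagents that add atoms: none
Why: SN2 opening of the terminal epoxide at CH2 by the acetylide, leaving the carbinol stereocentre untouched.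

Step 3
Reactants: 6 (S)-6-methylhept-6-en-1-yn-4-ol
Product: 8 (S,E)-3,7-dimethylocta-2,7-diene-1,5-diol, via alkenylalane 7 (not isolated)
Conditions: Me3Al (3 equiv), Cp2ZrCl2 (20 mol%), CH2Cl2, 0 → 25 °C; then n-BuLi, (CH2O)n, THF, −78 → 25 °C; aq HCl
Reagents that add atoms: trimethylaluminium (C[Al](C)C); paraformaldehyde (C=O)
Why: Negishi Zr-catalysed syn-carboalumination of the terminal alkyne, then trapping of the alanate with formaldehyde, fixes the E-trisubstituted C5=C10 alkene; the 1,1-disubstituted alkene is inert.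

Step 4
Reactants: 8 (S,E)-3,7-dimethylocta-2,7-diene-1,5-diol
Product: 9 (S,E)-8-chloro-2,6-dimethylocta-1,6-dien-4-ol
Conditions: NCS, Me2S, CH2Cl2, −20 → 0 °C
Reagents that add atoms: N-chlorosuccinimide (ClN1C(=O)CCC1=O)
Why: Corey–Kim chlorination converts only the primary allylic alcohol (SN2 on the alkoxysulfonium salt, no allylic shift) and leaves the secondary alcohol alone.

Step 5
Reactants: 9 (S,E)-8-chloro-2,6-dimethylocta-1,6-dien-4-ol; 10 methyl acetoacetate
Product: 11 methyl (S,E)-9-hydroxy-7,11-dimethyl-3-oxododeca-6,11-dienoate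
Conditions: 10 (2.5 equiv), NaH then n-BuLi, THF, 0 °C; then 9, 0 → 25 °C; aq HCl
Reagents that add atoms: none
Why: Weiler dianion γ-alkylation (SN2 at the primary allylic chloride, E-alkene retained); the excess dianion absorbs the free hydroxyl proton.

Step 6
Reactants: 11 methyl (S,E)-9-hydroxy-7,11-dimethyl-3-oxododeca-6,11-dienoate
Product: 12 methyl 2α-hydroxy-8-oxo-12-nordriman-11-oate
Conditions: SnCl4 (3 equiv), CH2Cl2, −78 → 0 °C; aq NaHCO3
Reagents that add atoms: none
Why: Cation–olefin (polyene) bicyclisation terminated by the β-keto ester enol; in the chair–chair fold the C2 hydroxyl sits equatorial (axial would be 1,3-diaxial to the C4 and C10 methyls), which sets 5α-H and 10β-CH3 (trans-decalin) from C2, while C9 is epimerisable and is reset in step 9.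

Step 7
Reactants: 13 (Z)-3-methylpent-2-en-4-yn-1-ol
Product: 14 (Z)-5-bromo-3-methylpent-3-en-1-yne
Conditions: PBr3 (0.4 equiv), pyridine (cat.), Et2O, −10 °C
Reagents that add atoms: phosphorus tribromide (BrP(Br)Br)
Why: SN2 bromination of the primary allylic alcohol at low temperature keeps the Z-enyne geometry.

Step 8
Reactants: 12 methyl 2α-hydroxy-8-oxo-12-nordriman-11-oate; 14 (Z)-5-bromo-3-methylpent-3-en-1-yne
Product: 15 methyl 2α-hydroxy-9α-[(2Z)-3-methylpent-2-en-4-yn-1-yl]-8-oxo-12-nordriman-11-oate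
Conditions: K2CO3, acetone, 25 → 50 °C
Reagents that add atoms: none
Why: C-alkylation of the β-keto ester enolate at C9 with the primary allylic bromide (SN2, Z retained); the C9 configuration formed here does not matter because C9 becomes planar in step 9.

Step 9
Reactants: 15 methyl 2α-hydroxy-9α-[(2Z)-3-methylpent-2-en-4-yn-1-yl]-8-oxo-12-nordriman-11-oate
Product: 18 (12Z)-2α,9α-dihydroxy-17-norlabd-12-en-14-yn-8-one, via potassium carboxylate 16 (not isolated), via hydroperoxide 17 (not isolated)
Conditions: TMSOK, THF, 25 °C; then 9-mesityl-10-methylacridinium perchlorate (5 mol%), O2 (1 atm), MeCN–H2O, 450 nm, 25 °C; then PPh3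
Reagents that add atoms: potassium trimethylsilanolate (C[Si](C)(C)[O-].[K+]); dioxygen (O=O)
Why: Proposed new method: silanolate ester cleavage then photocatalytic decarboxylative hydroxylation of the β-keto carboxylate (closest known: acridinium/O2 decarboxylative hydroxylation of carboxylic acids and Barton decarboxylative oxygenation); one-electron oxidation of 16 expels CO2 to give the planar tertiary α-keto C9 radical, O2 adds on the α-face anti to the axial C10 methyl so that the side chain ends β (9α-OH), and PPh3 reduces hydroperoxide 17.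

Step 10
Reactants: 18 (12Z)-2α,9α-dihydroxy-17-norlabd-12-en-14-yn-8-one
Product: 19 (12Z)-labda-8(17),12-dien-14-yne-2α,9α-diol
Conditions: Ph3PCH3Br, KOtBu (excess), THF–toluene, 0 → 60 °C
Reagents that add atoms: methyltriphenylphosphonium bromide (C[P+](c1ccccc1)(c1ccccc1)c1ccccc1.[Br-])
Why: Wittig methylenation of the C8 ketone, as practised on labdane 8-ketones; excess ylide covers the two hydroxyls and the alkyne C–H, and no stereocentre is affected.

Step 11
Reactants: 19 (12Z)-labda-8(17),12-dien-14-yne-2α,9α-diol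
Product: 21 (12Z)-2α,9α-dihydroxylabda-8(17),12-dien-14-yn-7-one, via 7α-alcohol 20 (not isolated)
Conditions: SeO2 (30 mol%), t-BuOOH, CH2Cl2, 0 → 25 °C; filter; then MnO2, CH2Cl2, 25 °C
Reagents that add atoms: selenium dioxide (O=[Se]=O); tert-butyl hydroperoxide (CC(C)(C)OO)
Why: SeO2 allylic oxidation (ene reaction then [2,3]-shift) puts OH on C7, the only allylic CH2 of the exocyclic alkene, and returns the double bond to C8=C17; MnO2 then oxidises only this allylic alcohol, so the C7 configuration is lost on purpose.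

Step 12
Reactants: 21 (12Z)-2α,9α-dihydroxylabda-8(17),12-dien-14-yn-7-one
Product: 22 (12Z)-2α,9α-dihydroxylabda-8(17),12,14-trien-7-one
Conditions: Zn(Cu/Ag), MeOH–H2O (1:1), 40 °C
Reagents that add atoms: none
Why: Boland semireduction of the conjugated terminal alkyne to the vinyl group under neutral conditions; the preformed Z C12=C13 bond and the enone are not touched.

Step 13
Reactants: 23 resorcinol
Product: 24 1,3-dimethoxybenzene
Conditions: Me2SO4, K2CO3, acetone, reflux
Reagents that add atoms: dimethyl sulfate (COS(=O)(=O)OC)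
Why: Williamson O-methylation of both phenols.

Step 14
Reactants: 24 1,3-dimethoxybenzene
Product: 26 3,5-dimethoxyphenol, via arylboronate 25 (not isolated)
Conditions: B2pin2 (0.5 equiv), [Ir(OMe)(cod)]2 (1 mol%), dtbpy (2 mol%), THF, 80 °C; then Oxone, acetone–H2O, 25 °C
Reagents that add atoms: bis(pinacolato)diboron (CC1(C)OB(OC1(C)C)B1OC(C)(C)C(C)(C)O1); Oxone (potassium peroxymonosulfate, [K+].[O-]S(=O)(=O)OO)
Why: Sterically controlled Ir-catalysed C–H borylation at C5 (meta to both OMe groups), then oxidation of the C–B bond in the same pot.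

Step 15
Reactants: 27 1,4-benzoquinone
Product: 28 benzene-1,2,4-triyl triacetate
Conditions: Ac2O, H2SO4 (cat.), 45 °C
Reagents that add atoms: acetic anhydride (CC(=O)OC(C)=O)
Why: Thiele–Winter acetoxylation (conjugate addition of acetate, enolisation, peracetylation).

Step 16
Reactants: 28 benzene-1,2,4-triyl triacetate
Product: 29 1,2,4-trimethoxybenzene
Conditions: Me2SO4, NaOH, MeOH–H2O, N2, 0 → 40 °C
Reagents that add atoms: dimethyl sulfate (COS(=O)(=O)OC)
Why: Saponification and in situ Williamson methylation under nitrogen, so the air-sensitive triol is never isolated.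

Step 17
Reactants: 29 1,2,4-trimethoxybenzene; 30 methyl 3-chloro-3-oxopropanoate
Product: 31 methyl 3-oxo-3-(2,4,5-trimethoxyphenyl)propanoate
Conditions: SnCl4, CH2Cl2, 0 → 25 °C
Reagents that add atoms: none
Why: Friedel–Crafts acylation at C5 of the arene (para to one OMe, ortho to another), the usual site for 1,2,4-trimethoxybenzene; the mild Lewis acid avoids ortho-demethylation.

Step 18
Reactants: 31 methyl 3-oxo-3-(2,4,5-trimethoxyphenyl)propanoate; 26 3,5-dimethoxyphenol
Product: 32 5,7-dimethoxy-2-(2,4,5-trimethoxyphenyl)-4H-chromen-4-one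
Conditions: neat, 240 °C (microwave), 20 min
Reagents that add atoms: none
Why: Mentzer thermal pyrone synthesis (transesterification to the aryl ester, intramolecular C-acylation ortho to oxygen, dehydration) gives the flavone; without acid the Pechmann coumarin path is avoided.

Step 19
Reactants: 32 5,7-dimethoxy-2-(2,4,5-trimethoxyphenyl)-4H-chromen-4-one
Product: 33 5-hydroxy-7-methoxy-2-(2,4,5-trimethoxyphenyl)-4H-chromen-4-one
Conditions: BCl3 (1.5 equiv), CH2Cl2, −78 → 0 °C; H2O
Reagents that add atoms: none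
Why: Chelation-controlled ether cleavage: boron bound to the C4 carbonyl removes only the peri 5-O-methyl group.

Step 20
Reactants: 33 5-hydroxy-7-methoxy-2-(2,4,5-trimethoxyphenyl)-4H-chromen-4-one
Product: 34 2-(5-hydroxy-7-methoxy-4-oxo-4H-chromen-2-yl)-5-methoxy-1,4-benzoquinone
Conditions: CAN (2.5 equiv), MeCN–H2O (2:1), 0 °C
Reagents that add atoms: water (O)
Why: CAN oxidative demethylation of the para-dimethoxy pair (2′,5′) of the most electron-rich ring gives the p-quinone and keeps the 4′-OMe; the carbonyl-deactivated, hydrogen-bonded A ring is not oxidised.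

Step 21
Reactants: 22 (12Z)-2α,9α-dihydroxylabda-8(17),12,14-trien-7-one; 34 2-(5-hydroxy-7-methoxy-4-oxo-4H-chromen-2-yl)-5-methoxy-1,4-benzoquinone
Product: 35 dichrostachine N
Conditions: 5 M LiClO4 in Et2O, 25 °C (or CH2Cl2, 13 kbar, 25 °C); chromatography
Reagents that add atoms: none
Why: Endo Diels–Alder reaction in which Li+ on the more basic C1=O of 34 makes C3 the electrophilic terminus (C15–C3, C12–C2) and endo addition to the Z-diene (C11 inside) gives the cis ring fusion with H-12 syn to the quinone carbonyls, i.e. the relative configuration of the three new centres of 35; the remote C9 centre does not control which quinone face reacts, so 35 is separated from the other endo diastereomer.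

## Compound list

1 | (S)-epichlorohydrin | ClC[C@@H]1CO1 | starting material
2 | isopropenylmagnesium bromide | CC(=C)[Mg]Br | starting material
3 | (S)-1-chloro-4-methylpent-4-en-2-ol | C=C(C)C[C@H](O)CCl | intermediate
4 | (S)-2-(2-methylprop-2-en-1-yl)oxirane | C=C(C)C[C@H]1CO1 | intermediate
5 | lithium acetylide–ethylenediamine complex | [Li+].[C-]#C.NCCN | starting material
6 | (S)-6-methylhept-6-en-1-yn-4-ol | C=C(C)C[C@H](O)CC#C | intermediate
7 | (S,E)-alkenyl(dimethyl)alane, O-dimethylalanyl alkoxide of 1-alumino-2,6-dimethylhepta-1,6-dien-4-ol | C=C(C)C[C@H](O[Al](C)C)C/C(C)=C/[Al](C)C | intermediate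
8 | (S,E)-3,7-dimethylocta-2,7-diene-1,5-diol | C=C(C)C[C@H](O)C/C(C)=C/CO | intermediate
9 | (S,E)-8-chloro-2,6-dimethylocta-1,6-dien-4-ol | C=C(C)C[C@H](O)C/C(C)=C/CCl | intermediate
10 | methyl acetoacetate | COC(=O)CC(C)=O | starting material
11 | methyl (S,E)-9-hydroxy-7,11-dimethyl-3-oxododeca-6,11-dienoate | C=C(C)C[C@H](O)C/C(C)=C/CCC(=O)CC(=O)OC | intermediate
12 | methyl 2α-hydroxy-8-oxo-12-nordriman-11-oate (trans-decalin, 5α-H, 10β-CH3, ester β on C9) | O=C1CC[C@H]2C(C)(C)C[C@H](O)C[C@]2(C)[C@H]1C(=O)OC | intermediate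
13 | (Z)-3-methylpent-2-en-4-yn-1-ol | OC/C=C(/C)C#C | starting material
14 | (Z)-5-bromo-3-methylpent-3-en-1-yne | BrC/C=C(/C)C#C | intermediate
15 | methyl 2α-hydroxy-9α-[(2Z)-3-methylpent-2-en-4-yn-1-yl]-8-oxo-12-nordriman-11-oate | O=C1CC[C@H]2C(C)(C)C[C@H](O)C[C@]2(C)[C@@]1(C/C=C(/C)C#C)C(=O)OC | intermediate
16 | potassium 2α-hydroxy-9α-[(2Z)-3-methylpent-2-en-4-yn-1-yl]-8-oxo-12-nordriman-11-oate | O=C1CC[C@H]2C(C)(C)C[C@H](O)C[C@]2(C)[C@@]1(C/C=C(/C)C#C)C(=O)[O-].[K+] | intermediate
17 | (12Z)-9α-hydroperoxy-2α-hydroxy-17-norlabd-12-en-14-yn-8-one | O=C1CC[C@H]2C(C)(C)C[C@H](O)C[C@]2(C)[C@@]1(OO)C/C=C(/C)C#C | intermediate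
18 | (12Z)-2α,9α-dihydroxy-17-norlabd-12-en-14-yn-8-one | O=C1CC[C@H]2C(C)(C)C[C@H](O)C[C@]2(C)[C@@]1(O)C/C=C(/C)C#C | intermediate
19 | (12Z)-labda-8(17),12-dien-14-yne-2α,9α-diol | C=C1CC[C@H]2C(C)(C)C[C@H](O)C[C@]2(C)[C@@]1(O)C/C=C(/C)C#C | intermediate
20 | (12Z)-labda-8(17),12-dien-14-yne-2α,7α,9α-triol | C=C1[C@H](O)C[C@H]2C(C)(C)C[C@H](O)C[C@]2(C)[C@@]1(O)C/C=C(/C)C#C | intermediate
21 | (12Z)-2α,9α-dihydroxylabda-8(17),12-dien-14-yn-7-one | C=C1C(=O)C[C@H]2C(C)(C)C[C@H](O)C[C@]2(C)[C@@]1(O)C/C=C(/C)C#C | intermediate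
22 | (12Z)-2α,9α-dihydroxylabda-8(17),12,14-trien-7-one | C=C1C(=O)C[C@H]2C(C)(C)C[C@H](O)C[C@]2(C)[C@@]1(O)C/C=C(/C)C=C | intermediate
23 | resorcinol | Oc1cccc(O)c1 | starting material
24 | 1,3-dimethoxybenzene | COc1cccc(OC)c1 | intermediate
25 | 2-(3,5-dimethoxyphenyl)-4,4,5,5-tetramethyl-1,3,2-dioxaborolane | COc1cc(OC)cc(c1)B1OC(C)(C)C(C)(C)O1 | intermediate
26 | 3,5-dimethoxyphenol | COc1cc(O)cc(OC)c1 | intermediate
27 | 1,4-benzoquinone | O=C1C=CC(=O)C=C1 | starting material
28 | benzene-1,2,4-triyl triacetate | CC(=O)Oc1ccc(OC(C)=O)c(OC(C)=O)c1 | intermediate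
29 | 1,2,4-trimethoxybenzene | COc1ccc(OC)c(OC)c1 | intermediate
30 | methyl 3-chloro-3-oxopropanoate | COC(=O)CC(Cl)=O | starting material
31 | methyl 3-oxo-3-(2,4,5-trimethoxyphenyl)propanoate | COC(=O)CC(=O)c1cc(OC)c(OC)cc1OC | intermediate
32 | 5,7-dimethoxy-2-(2,4,5-trimethoxyphenyl)-4H-chromen-4-one | COc1cc(OC)c(cc1OC)-c1cc(=O)c2c(OC)cc(OC)cc2o1 | intermediate
33 | 5-hydroxy-7-methoxy-2-(2,4,5-trimethoxyphenyl)-4H-chromen-4-one | COc1cc(OC)c(cc1OC)-c1cc(=O)c2c(O)cc(OC)cc2o1 | intermediate
34 | 2-(5-hydroxy-7-methoxy-4-oxo-4H-chromen-2-yl)-5-methoxy-1,4-benzoquinone | COC1=CC(=O)C(=CC1=O)c1cc(=O)c2c(O)cc(OC)cc2o1 | intermediate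
35 | dichrostachine N | C=C1C(=O)C[C@H]2C(C)(C)C[C@H](O)C[C@]2(C)[C@@]1(O)C[C@@H]1C(C)=CC[C@H]2C(=O)C(OC)=CC(=O)[C@@]12c1cc(=O)c2c(O)cc(OC)cc2o1 | target

## Step count and risks

Total step count: 21. Longest linear sequence: 12 steps (1–6, 8–12, 21).

**Step 21** is the most likely to fail. The Z-diene is a sluggish diene, the regiochemistry rests on electronic bias alone, and nothing in 22 decides which face of the quinone reacts. The fallback replaces substrate control by reagent control. It sets out from 22, which is silylated (TMSOTf, 2,6-lutidine) to the 2,9-bis(trimethylsilyl) ether F5. F5 is combined with 34 under Corey's cationic o-tolyl oxazaborolidine triflimide (20 mol%, CH2Cl2, −78 → −20 °C), using the catalyst antipode that shields the unwanted quinone face, to give the bis-silylated adduct F6. Desilylation with 1 M HCl in THF brings the route back at 35.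

**Step 9** is a new combination of known reactions; ester cleavage could trigger retro-Claisen opening, and the β-keto carboxylate could lose CO2 without oxidation. The fallback separates decarboxylation from oxygenation. It sets out from 15, which is dealkoxycarbonylated (Krapcho: LiCl, wet DMSO, 150 °C) to the 9α-H ketone F1. Gardner–Barton enolate autoxidation of F1 (KOtBu, O2, P(OEt)3, t-BuOH–DME, −20 °C) hydroxylates the tertiary α-position through hydroperoxide 17, and the route is rejoined at 18.

**Step 11** may not be chemoselective, because SeO2 can also attack the allylic methyl and methylene of the enyne. The fallback builds the C7 oxygen by a hydroxyl-directed singlet-oxygen ene reaction instead. It sets out from 18 (bypassing 19): the kinetic enolate (LDA, then Comins' reagent) gives the enol triflate F2, and Me2CuLi converts it into the Δ7-8-methyl diol F3. Schenck ene reaction (O2, tetraphenylporphyrin, hν) abstracts a C17 hydrogen geminal to the carbinol and gives the 7α-hydroperoxide F4. PPh3 reduces F4, and the route is rejoined at 20, which is oxidised with MnO2 as in the second stage of step 11.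

## Further compounds

F1 | step 9 | (12Z)-2α-hydroxy-17-norlabd-12-en-14-yn-8-one (9α-H, side chain β) | O=C1CC[C@H]2C(C)(C)C[C@H](O)C[C@]2(C)[C@H]1C/C=C(/C)C#C
F2 | step 11 | (12Z)-2α,9α-dihydroxy-17-norlabda-7,12-dien-14-yn-8-yl trifluoromethanesulfonate | O=S(=O)(OC1=CC[C@H]2C(C)(C)C[C@H](O)C[C@]2(C)[C@@]1(O)C/C=C(/C)C#C)C(F)(F)F
F3 | step 11 | (12Z)-labda-7,12-dien-14-yne-2α,9α-diol | CC1=CC[C@H]2C(C)(C)C[C@H](O)C[C@]2(C)[C@@]1(O)C/C=C(/C)C#C
F4 | step 11 | (12Z)-7α-hydroperoxylabda-8(17),12-dien-14-yne-2α,9α-diol | C=C1[C@H](OO)C[C@H]2C(C)(C)C[C@H](O)C[C@]2(C)[C@@]1(O)C/C=C(/C)C#C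
F5 | step 21 | (12Z)-2α,9α-bis(trimethylsilyloxy)labda-8(17),12,14-trien-7-one | C=C1C(=O)C[C@H]2C(C)(C)C[C@H](O[Si](C)(C)C)C[C@]2(C)[C@@]1(O[Si](C)(C)C)C/C=C(/C)C=C
F6 | step 21 | dichrostachine N 2,9-bis(trimethylsilyl) ether | C=C1C(=O)C[C@H]2C(C)(C)C[C@H](O[Si](C)(C)C)C[C@]2(C)[C@@]1(O[Si](C)(C)C)C[C@@H]1C(C)=CC[C@H]2C(=O)C(OC)=CC(=O)[C@@]12c1cc(=O)c2c(O)cc(OC)cc2o1
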